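**Plan**
- Retrosynthesis: the C(sp)–C(sp2) bond of the enyne is cut first (Sonogashira), giving an ethynyl-tetrahydrofuran and a bromo-iodo-triene. The ethynyl carbon and one excised formyl carbon are then traced back to the two carbons of an alkene bridge. Last, ring bonds C2–C3 and C4–C5 are cut together (Diels–Alder).
- Enabling feature: ring O1 lies between the two stereocentres C2 and C5, with the unsubstituted C3H2–C4H2 unit opposite. O1, C2 and C5 are therefore the oxygen and the two α-carbons of a furan (diene termini), and C3–C4 is a dienophile. The tetrahydrofuran is the oxygen-bridged five-membered ring of a 7-oxabicyclo[2.2.1]heptene.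
- Forward: a 2-alkylfuran that already carries the ester chain adds an acrylimide (ethylene equivalent). The acyl carbon is removed, and the carbon bridge is cleaved to two cis hydroxymethyl groups. The one on C5 becomes the alkyne, the one on C2 is excised, and the side chain is coupled last.
- Stereochemistry: both C–O stereocentres are set in the cycloaddition by a chiral copper–bis(oxazoline) catalyst. The bicycle forces the bridgehead ester chain on C2 to lie trans to the bridge carbon on C5. Decarbonylation with retention then puts H where the other bridge carbon stood, which gives the 2,5-trans ring. The E-alkenes come from hydrozirconation, Wittig and Takai reactions.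

Key step: step 2

Remark: the facial sense of the copper–bis(oxazoline) cycloaddition is assumed to be the same for the 2-alkylfuran as for furan itself. Cyclopentadienyl ligands are drawn σ-bonded, and spent metal species are written as ions in SMILES.

Step 1
Reactants: 1 furan; 2 4-bromo-1,1,1-trimethoxybutane (trimethyl 4-bromoorthobutyrate)
Product: 5 methyl 4-(furan-2-yl)butanoate, via 2-furyllithium 3 (not isolated), via 2-(4,4,4-trimethoxybutyl)furan 4 (not isolated)
Conditions: n-BuLi, THF, -20 to 0 °C; then 2, DMPU, 0 °C to rt; aq. citric acid work-up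
Reagents that add atoms: water, O
Why: α-Lithiation of furan and SN2 alkylation of the furyllithium by the primary bromide should install the chain, the ortho ester protecting the carboxyl from the organolithium and hydrolysing to the methyl ester on mild aqueous acid work-up.

Step 2
Reactants: 5 methyl 4-(furan-2-yl)butanoate; 6 3-acryloyl-1,3-oxazolidin-2-one
Product: 7 methyl 4-[(1S,2S,4S)-2-(2-oxo-1,3-oxazolidine-3-carbonyl)-7-oxabicyclo[2.2.1]hept-5-en-1-yl]butanoate (ortho-endo adduct)
Conditions: [Cu((S,S)-t-Bu-box)](SbF6)2 (10 mol%), 4 Å MS, CH2Cl2, -78 °C; cold chromatography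
Reagents that add atoms: none
Why: The s-cis acrylimide chelated to divalent copper is a strongly LUMO-lowered dienophile that should undergo a concerted, asynchronous normal-demand [4+2] cycloaddition with the furan, the unsubstituted furan C5 bonding to the β-carbon and the substituted C2 to the α-carbon, so that both ring C–C bonds of the later tetrahydrofuran form together. The closest known reaction is the same copper–bis(oxazoline)-catalysed Diels–Alder reaction of parent furan with this imide. The step closes the six-membered carbocycle C1–C2–C3–C4–C5=C6 and with it the oxygen-bridged five-membered ring O7–C1–C2–C3–C4 in a suprafacial [4π+2π] mode. C1 and C4 are fixed by the furan face that adds, which is dictated by the tert-butyl groups of the (S,S)-ligand shielding one face of the bound dienophile together with endo approach; C2 follows the endo rule and is deleted later. The step needs ortho regioselectivity (largest HOMO coefficient at the unsubstituted furan α-carbon pairing with the acrylimide β-carbon), endo selectivity and kinetic control (-78 °C, no warming before the alkene is removed, because the adduct can revert). Ortho-exo and meta-endo adducts would lead to the enantiomeric ring system once the acyl carbon is gone, so only the purified ortho-endo isomer is carried on.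

Step 3
Reactants: 7 ortho-endo adduct
Product: 8 methyl 4-[(1R,2S,4S,5R,6S)-5,6-dihydroxy-2-(2-oxo-1,3-oxazolidine-3-carbonyl)-7-oxabicyclo[2.2.1]heptan-1-yl]butanoate
Conditions: OsO4 (2 mol%), NMO, acetone/H2O, 0 °C
Reagents that add atoms: N-methylmorpholine N-oxide, C[N+]1([O-])CCOCC1; water, O
Why: Catalytic syn-dihydroxylation should occur on the exo face of the strained alkene (anti to the endo imide), which stops cycloreversion and removes the alkene before the radical step.

Step 4
Reactants: 8 diol imide
Product: 9 (1R,2S,4S,5R,6S)-5,6-dihydroxy-1-(4-methoxy-4-oxobutyl)-7-oxabicyclo[2.2.1]heptane-2-carboxylic acid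
Conditions: LiOH, H2O2, THF/H2O, 0 °C; Na2SO3; aq. HCl to pH 3
Reagents that add atoms: hydrogen peroxide, OO
Why: Hydroperoxide cleavage of the N-acyl oxazolidinone attacks the exocyclic imide carbonyl selectively, so the methyl ester should survive, and the endo acid cannot lactonise onto the exo hydroxyl groups.

Step 5
Reactants: 9 diol acid
Product: 10 methyl 4-[(1R,4S,5R,6S)-5,6-dihydroxy-7-oxabicyclo[2.2.1]heptan-1-yl]butanoate
Conditions: 9-mesityl-10-phenylacridinium BF4 (5 mol%), PhSSPh (10 mol%), i-Pr2NEt (20 mol%), CF3CH2OH, 450 nm, rt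
Reagents that add atoms: none
Why: Photoredox hydrodecarboxylation (carboxylate oxidation, loss of CO2, hydrogen-atom transfer from thiophenol) should turn C2 into CH2; no alkene is left for the secondary radical to add to, and the deleted centre carries no stereochemical information that is needed.

Step 6
Reactants: 10 bicyclic diol
Product: 12 methyl 4-[(2R,5S)-2,5-bis(hydroxymethyl)oxolan-2-yl]butanoate, via methyl 4-[(2R,5S)-2,5-diformyloxolan-2-yl]butanoate 11 (not isolated)
Conditions: NaIO4, THF/H2O, 0 °C; then NaBH4, MeOH, 0 °C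
Reagents that add atoms: none
Why: Periodate glycol cleavage should open the carbon bridge to two cis formyl groups on the oxolane, and immediate borohydride reduction removes the epimerisable C5 aldehyde while the ester is inert at 0 °C.

Step 7
Reactants: 12 diol
Product: 13 methyl 4-[(2R,5S)-5-({[tert-butyl(dimethyl)silyl]oxy}methyl)-2-(hydroxymethyl)oxolan-2-yl]butanoate
Conditions: TBSCl (1.05 equiv), imidazole, CH2Cl2, -30 °C
Reagents that add atoms: tert-butyldimethylsilyl chloride, CC(C)(C)[Si](C)(C)Cl
Why: Selective silylation is expected because the hydroxymethyl on the fully substituted C2 is neopentyl-like and reacts much more slowly than the one on the tertiary C5.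

Step 8
Reactants: 13 mono-silyl ether
Product: 14 methyl 4-[(2R,5S)-5-({[tert-butyl(dimethyl)silyl]oxy}methyl)-2-formyloxolan-2-yl]butanoate
Conditions: DMP, NaHCO3, CH2Cl2, 0 °C to rt
Reagents that add atoms: none
Why: Dess–Martin oxidation of the hindered primary alcohol should give an aldehyde that has no α-hydrogen and therefore cannot epimerise.

Step 9
Reactants: 14 quaternary aldehyde
Product: 15 methyl 4-[(2R,5S)-5-({[tert-butyl(dimethyl)silyl]oxy}methyl)oxolan-2-yl]butanoate
Conditions: RhCl(PPh3)3 (1.2 equiv), PhCN, 130 °C
Reagents that add atoms: none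
Why: In the Tsuji–Wilkinson decarbonylation, formyl C–H oxidative addition to monovalent rhodium, CO de-insertion and C–H reductive elimination proceed with retention at the migrating carbon, so hydrogen should take the place of the formyl group cis to the silyloxymethyl arm and leave the ester chain trans to it.

Step 10
Reactants: 15 trans silyl ether
Product: 16 methyl 4-[(2R,5S)-5-(hydroxymethyl)oxolan-2-yl]butanoate
Conditions: CSA (10 mol%), MeOH, 0 °C to rt
Reagents that add atoms: none
Why: Acid-catalysed methanolysis should cleave the primary silyl ether, and methanol cannot change the methyl ester.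

Step 11
Reactants: 16 alcohol
Product: 17 methyl 4-[(2R,5S)-5-formyloxolan-2-yl]butanoate
Conditions: DMP, NaHCO3, CH2Cl2, 0 °C; used crude
Reagents that add atoms: none
Why: Buffered Dess–Martin oxidation should give the α-alkoxy aldehyde under non-basic conditions, so C5 is not expected to epimerise.

Step 12
Reactants: 17 aldehyde
Product: 18 methyl 4-[(2R,5S)-5-ethynyloxolan-2-yl]butanoate
Conditions: dimethyl (1-diazo-2-oxopropyl)phosphonate, K2CO3, MeOH, 0 °C to rt
Reagents that add atoms: dimethyl (1-diazo-2-oxopropyl)phosphonate (Ohira–Bestmann reagent), CC(=O)C(=[N+]=[N-])P(=O)(OC)OC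
Why: Seyferth–Gilbert homologation with the Ohira–Bestmann reagent should convert the formyl group into the terminal alkyne under carbonate conditions that are mild enough for α-alkoxy aldehydes and neutral toward the methyl ester.

Step 13
Reactants: 19 hept-6-yn-1-ol
Product: 21 (6E)-7-iodohept-6-en-1-ol, via alkenylzirconocene 20 (not isolated)
Conditions: Cp2Zr(H)Cl (2.3 equiv), THF, rt; I2, 0 °C; aq. HCl work-up
Reagents that add atoms: iodine, II
Why: Hydrozirconation adds Zr–H syn with zirconium at the terminal carbon (the first equivalent is consumed by the hydroxyl group), and iodinolysis with retention should give the E-vinyl iodide.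

Step 14
Reactants: 21 iodo-alkenol
Product: 22 (6E)-7-iodohept-6-enal
Conditions: DMP, NaHCO3, CH2Cl2, 0 °C to rt
Reagents that add atoms: none
Why: Dess–Martin oxidation of the primary alcohol should leave the vinyl iodide untouched.

Step 15
Reactants: 22 iodo-enal precursor aldehyde
Product: 23 (2E,8E)-9-iodonona-2,8-dienal
Conditions: Ph3P=CHCHO (1.2 equiv), toluene, 80 °C
Reagents that add atoms: (triphenylphosphoranylidene)acetaldehyde, O=CC=P(c1ccccc1)(c1ccccc1)c1ccccc1
Why: Wittig reaction with the stabilised formyl ylide should give the two-carbon-homologated E-enal.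

Step 16
Reactants: 23 iodo-dienal
Product: 24 (1E,3E,9E)-1-bromo-10-iododeca-1,3,9-triene
Conditions: CrCl2 (6 equiv), CHBr3 (2 equiv), THF, 0 °C to rt
Reagents that add atoms: bromoform, BrC(Br)Br
Why: Takai olefination through the geminal dichromium reagent should deliver the E-bromoalkene from the enal, and the vinyl iodide is inert to CrCl2 in the absence of nickel.

Step 17
Reactants: 18 ethynyl-oxolane; 24 bromo-iodo-triene
Product: 25 methyl 4-[(2R,5S)-5-[(3E,9E,11E)-12-bromododeca-3,9,11-trien-1-yn-1-yl]oxolan-2-yl]butanoate
Conditions: Pd(PPh3)4 (5 mol%), CuI (10 mol%), i-Pr2NH, THF, rt, degassed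
Reagents that add atoms: none
Why: In the Sonogashira coupling, zerovalent palladium should insert into the vinyl C–I bond much faster than into the dienyl C–Br bond at room temperature, and the copper acetylide couples with retention of the E geometry.

**Compound list**
1 | furan | c1ccoc1 | starting material
2 | 4-bromo-1,1,1-trimethoxybutane | COC(OC)(OC)CCCBr | starting material
3 | 2-furyllithium | [Li]c1ccco1 | intermediate
4 | 2-(4,4,4-trimethoxybutyl)furan | COC(OC)(OC)CCCc1ccco1 | intermediate
5 | methyl 4-(furan-2-yl)butanoate | COC(=O)CCCc1ccco1 | intermediate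
6 | 3-acryloyl-1,3-oxazolidin-2-one | C=CC(=O)N1CCOC1=O | starting material
7 | methyl 4-[(1S,2S,4S)-2-(2-oxo-1,3-oxazolidine-3-carbonyl)-7-oxabicyclo[2.2.1]hept-5-en-1-yl]butanoate (imide endo, next to the substituted bridgehead) | COC(=O)CCC[C@]12[C@@H](C(=O)N3CCOC3=O)C[C@H](O1)C=C2 | intermediate
8 | methyl 4-[(1R,2S,4S,5R,6S)-5,6-dihydroxy-2-(2-oxo-1,3-oxazolidine-3-carbonyl)-7-oxabicyclo[2.2.1]heptan-1-yl]butanoate (exo,exo-diol) | COC(=O)CCC[C@]12[C@@H](C(=O)N3CCOC3=O)C[C@H](O1)[C@H](O)[C@@H]2O | intermediate
9 | (1R,2S,4S,5R,6S)-5,6-dihydroxy-1-(4-methoxy-4-oxobutyl)-7-oxabicyclo[2.2.1]heptane-2-carboxylic acid | COC(=O)CCC[C@]12[C@@H](C(=O)O)C[C@H](O1)[C@H](O)[C@@H]2O | intermediate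
10 | methyl 4-[(1R,4S,5R,6S)-5,6-dihydroxy-7-oxabicyclo[2.2.1]heptan-1-yl]butanoate | COC(=O)CCC[C@]12CC[C@H](O1)[C@H](O)[C@@H]2O | intermediate
11 | methyl 4-[(2R,5S)-2,5-diformyloxolan-2-yl]butanoate (formyl groups cis) | COC(=O)CCC[C@]1(C=O)CC[C@@H](C=O)O1 | intermediate
12 | methyl 4-[(2R,5S)-2,5-bis(hydroxymethyl)oxolan-2-yl]butanoate | COC(=O)CCC[C@]1(CO)CC[C@@H](CO)O1 | intermediate
13 | methyl 4-[(2R,5S)-5-({[tert-butyl(dimethyl)silyl]oxy}methyl)-2-(hydroxymethyl)oxolan-2-yl]butanoate | COC(=O)CCC[C@]1(CO)CC[C@@H](CO[Si](C)(C)C(C)(C)C)O1 | intermediate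
14 | methyl 4-[(2R,5S)-5-({[tert-butyl(dimethyl)silyl]oxy}methyl)-2-formyloxolan-2-yl]butanoate | COC(=O)CCC[C@]1(C=O)CC[C@@H](CO[Si](C)(C)C(C)(C)C)O1 | intermediate
15 | methyl 4-[(2R,5S)-5-({[tert-butyl(dimethyl)silyl]oxy}methyl)oxolan-2-yl]butanoate (2,5-trans) | COC(=O)CCC[C@@H]1CC[C@@H](CO[Si](C)(C)C(C)(C)C)O1 | intermediate
16 | methyl 4-[(2R,5S)-5-(hydroxymethyl)oxolan-2-yl]butanoate | COC(=O)CCC[C@@H]1CC[C@@H](CO)O1 | intermediate
17 | methyl 4-[(2R,5S)-5-formyloxolan-2-yl]butanoate | COC(=O)CCC[C@@H]1CC[C@@H](C=O)O1 | intermediate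
18 | methyl 4-[(2R,5S)-5-ethynyloxolan-2-yl]butanoate | COC(=O)CCC[C@@H]1CC[C@@H](C#C)O1 | intermediate
19 | hept-6-yn-1-ol | C#CCCCCCO | starting material
20 | chlorobis(cyclopentadienyl)[(1E)-7-{[chlorobis(cyclopentadienyl)zirconio]oxy}hept-1-en-1-yl]zirconium | Cl[Zr](C1C=CC=C1)(C1C=CC=C1)/C=C/CCCCCO[Zr](Cl)(C1C=CC=C1)C1C=CC=C1 | intermediate
21 | (6E)-7-iodohept-6-en-1-ol | OCCCCC/C=C/I | intermediate
22 | (6E)-7-iodohept-6-enal | O=CCCCC/C=C/I | intermediate
23 | (2E,8E)-9-iodonona-2,8-dienal | O=C/C=C/CCCC/C=C/I | intermediate
24 | (1E,3E,9E)-1-bromo-10-iododeca-1,3,9-triene | Br/C=C/C=C/CCCC/C=C/I | intermediate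
25 | methyl 4-[(2R,5S)-5-[(3E,9E,11E)-12-bromododeca-3,9,11-trien-1-yn-1-yl]oxolan-2-yl]butanoate | COC(=O)CCC[C@@H]1CC[C@@H](C#C/C=C/CCCC/C=C/C=C/Br)O1 | target

Total step count: 17. Longest linear sequence: 13 steps (steps 1 to 12, then step 17); steps 13 to 16 make the side-chain partner.

**Steps most likely to fail**

Step 9. β-Hydride elimination from the tertiary α-alkoxyalkyl rhodium hydride may outrun C–H reductive elimination and give an enol ether instead of 15. The fallback turns this elimination into the plan and sets C2 by a directed hydrogenation. It sets out from 14. Rhodium-catalysed transfer dehydroformylation ([Rh(cod)OMe]2, Xantphos, 3-methoxybenzoic acid, norbornadiene as acceptor, THF, 80 °C) should give the endocyclic enol ether methyl 4-[(5S)-5-({[tert-butyl(dimethyl)silyl]oxy}methyl)-4,5-dihydrofuran-2-yl]butanoate F1. TBAF in THF should free the alcohol methyl 4-[(5S)-5-(hydroxymethyl)-4,5-dihydrofuran-2-yl]butanoate F2. Hydroxyl-directed hydrogenation with [Ir(cod)(PCy3)(py)]PF6 under H2 in CH2Cl2 should deliver hydrogen to C2 from the face of the hydroxymethyl group, which places the chain trans. The fallback comes back to the route at 16.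

Step 2. The Lewis acid may induce Friedel–Crafts conjugate addition at C5 of the electron-rich furan or cycloreversion, and incomplete regio- or endo-control would erode the enantiomeric purity once the acyl carbon is removed. The fallback replaces catalyst control by auxiliary control with separation of diastereomers and uses no Lewis acid. It sets out from 5. Thermal cycloaddition with (4S)-3-acryloyl-4-benzyl-1,3-oxazolidin-2-one under 1.3 GPa in CH2Cl2 at room temperature should give diastereomeric adducts. The ortho-endo adduct of the required ring configuration, methyl 4-[(1S,2S,4S)-2-{[(4S)-4-benzyl-2-oxo-1,3-oxazolidin-3-yl]carbonyl}-7-oxabicyclo[2.2.1]hept-5-en-1-yl]butanoate F3, is purified by chromatography or crystallisation. Dihydroxylation as in step 3 should give methyl 4-[(1R,2S,4S,5R,6S)-2-{[(4S)-4-benzyl-2-oxo-1,3-oxazolidin-3-yl]carbonyl}-5,6-dihydroxy-7-oxabicyclo[2.2.1]heptan-1-yl]butanoate F4. Hydroperoxide cleavage as in step 4 comes back to the route at 9.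

Step 17. Zerovalent palladium may also insert into the dienyl C–Br bond (oligomerisation, loss of bromide), and the alkyne may homocouple. The fallback installs the bromoalkene after the coupling. It sets out from 18 and 23. Coupling under the same Pd/Cu conditions with iodo-dienal 23, which carries no second halide, should give methyl 4-[(2R,5S)-5-[(3E,9E)-11-oxoundeca-3,9-dien-1-yn-1-yl]oxolan-2-yl]butanoate F5. Takai bromo-olefination (CrCl2, CHBr3, THF, 0 °C) then comes back to the route at 25, and step 16 is not needed.

**Further compounds**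
F1 | step 9 | methyl 4-[(5S)-5-({[tert-butyl(dimethyl)silyl]oxy}methyl)-4,5-dihydrofuran-2-yl]butanoate | COC(=O)CCCC1=CC[C@@H](CO[Si](C)(C)C(C)(C)C)O1
F2 | step 9 | methyl 4-[(5S)-5-(hydroxymethyl)-4,5-dihydrofuran-2-yl]butanoate | COC(=O)CCCC1=CC[C@@H](CO)O1
F3 | step 2 | methyl 4-[(1S,2S,4S)-2-{[(4S)-4-benzyl-2-oxo-1,3-oxazolidin-3-yl]carbonyl}-7-oxabicyclo[2.2.1]hept-5-en-1-yl]butanoate | COC(=O)CCC[C@]12[C@@H](C(=O)N3[C@@H](Cc4ccccc4)COC3=O)C[C@H](O1)C=C2
F4 | step 2 | methyl 4-[(1R,2S,4S,5R,6S)-2-{[(4S)-4-benzyl-2-oxo-1,3-oxazolidin-3-yl]carbonyl}-5,6-dihydroxy-7-oxabicyclo[2.2.1]heptan-1-yl]butanoate | COC(=O)CCC[C@]12[C@@H](C(=O)N3[C@@H](Cc4ccccc4)COC3=O)C[C@H](O1)[C@H](O)[C@@H]2O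
F5 | step 17 | methyl 4-[(2R,5S)-5-[(3E,9E)-11-oxoundeca-3,9-dien-1-yn-1-yl]oxolan-2-yl]butanoate | COC(=O)CCC[C@@H]1CC[C@@H](C#C/C=C/CCCC/C=C/C=O)O1
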